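What is left over in the summer flask once its solid substrate has dissolved tells me what the target does next.

| flask | solid substrate | gas | remark | time |
|---|---|---|---|---|
| summer | 0.025 M | 9.1 mM (held) | run made earlier |  |
| winter | 0.10 M | 9.1 mM (held) | run made earlier |  |
| flask | 0.050 M | 9.1 mM (held) |  | 4.0 min |

| run | time / min | target / % | dissolved substrate / % | solid substrate / % |
|---|---|---|---|---|
| summer | 0.833 | 20 | 51 | 27 |
| summer | 1.50 | 41 | 51 | 0 |
| summer | 2.50 | 58 | 18 | 0 |
| summer | 3.00 | 59 | 10 | 0 |
| summer | 4.00 | 50 | 1 | 3 |
| winter | 0.333 | 0 | 7 | 90 |
| winter | 0.667 | 0 | 10 | 85 |
| winter | 1.00 | 2 | 16 | 79 |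
| winter | 2.00 | 13 | 18 | 61 |
| winter | 4.00 | 21 | 21 | 25 |

(readings scatter by 2 percentage points)

- percent here means solid substrate units held: one side product counts as two
- solid substrate is a solid; its amount is given per volume of the solution
- at the start none of coupling partner is dissolved
- the earlier runs were read with a standard deviation of 2 percentage points
- steps thought possible: solid substrate <-> dissolved substrate; dissolved substrate + coupling partner -> target; gas <-> coupling partner; solid substrate + target -> side product; target <-> isomer of the product
- at the start none of the solid substrate is in solution
- dissolved substrate means what is dissolved; the solid is not counted in it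

* target at 4.0 min, in percent of the solid substrate charged
* concentration of dissolved substrate in solution at 4.0 min, in percent of saturation

I read the summer table row against row. Solid substrate reads 0 % at 3.00 min and 3 % at 4.00 min, at a scatter of 2 percentage points. Dissolved substrate that couples stays inside the sum of target and dissolved substrate, so a fall in that sum is target leaving. It falls by 18 points between those rows.

I replace the target curve there by its mean, 54.5 %; the logarithmic mean gives 54.4 %, so the swap costs little. The loss constant kL, the first-order rate constant of target leaving, is the fall per minute over the mean target: 0.330 min⁻¹. The rows from 1.50 min to 2.50 min read 0.323 min⁻¹. Its time constant, 3.03 min, is shorter than the 4.0 min asked.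

The forecast gives 48 % target and 22 % of saturation, starting from “Summer shows target lost after the solid is gone”. My own reckoning takes a straight rise to that target, so its mean is half of it, and gives 31.7 % isomer of the product at 4.0 min.

The flask gives 48.7 % target and 21.4 % of saturation, and the forecast stands within its margins.

    solid substrate ⇌ dissolved substrate, rate k1*(cs1 - [dissolved substrate]) while solid is left; crystals form when [dissolved substrate] > cs1 (solubility = 37.0 mM, k = 0.0120 s⁻¹)
    dissolved substrate + coupling partner → target (k = 2.00 M⁻¹ s⁻¹)
    gas ⇌ coupling partner, rate k3*(csat - [coupling partner]) (kL = 0.0650 s⁻¹)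
    solid substrate + target → side product (k = 0.0840 M⁻¹ s⁻¹)
    target ⇌ isomer of the product (K = 5.10, k = 0.00480 s⁻¹)

Left to 8.00 min, this flask holds 29.1 % target. At 4.00 min it holds 28.2 % isomer of the product, below my 31.7 %. For the neighbour flask read at 2.5 min, with 35.1 % target, kL and the same straight rise give 14.5 %; that flask holds 10.9 % isomer of the product.

The numbers in the tables come from a simulation with made-up constants.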